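## Structural features

The target is a resveratrol trimer built on a central benzene ring (ring A). Ring A carries, on three neighbouring carbons, C3 of a first trans-2,3-diaryl-2,3-dihydrobenzofuran, a benzylic CH2 (C9) and C3' of a second trans-2-aryl-2,3-dihydrobenzofuran; its two oxygens are the two furan oxygens and only one ring A carbon bears hydrogen. C3' also belongs to a seven-membered carbocycle (ring C), made of C3', two ring A carbons, C9, the 4-hydroxyphenyl-bearing methine C8 and two adjacent carbons of a second resorcinol ring (ring D). There are five stereocentres: the vicinal pairs C2/C3 and C2'/C3' (each trans) lie on opposite flanks of ring A and barely sense each other, and C8 stands 1,4 to C3' across ring C. Fragile elements are the six free phenols, the benzylic C–O bonds at C2 and C2' (each next to a 4-oxygenated aryl group, so acid ionises them with epimerisation or ring opening) and the doubly benzylic C3–H, C3'–H and C8–H bonds (strong base can expel the phenoxide or scramble C8). The real difficulty is the hexasubstituted ring A with three different carbon substituents, three stereochemical elements that must be set independently, and a seven-membered ring wedged between two hindered arenes. The key step exploits ring D: going round it from the fusion carbon bonded to C3' one meets CH, C–O, CH, C–O and the fusion carbon bonded to C8, which is the pattern a vinylketene and a terminal siloxyalkyne deliver. Ring D can therefore be grown on the C=C bond of a preformed ring C.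

## Logic of the disconnections

37 ⇒ 36 ⇒ 35. Five O–CH3 bonds and one O–Si bond are cut. Methyl ethers are the simplest phenol protection that should survive the organolithium, Grignard, carbene, chromium and photochemical steps alike. The demand is that the two benzylic aryl ethers survive BBr3; the trans arrangement at both rings is the thermodynamic one, so reversible ionisation at C2 or C2' does no harm.

35 ⇒ 32 + 33. Four C–C bonds of ring D are cut, one of them the bond that the Wolff shift makes. This removes a whole arene and leaves a cycloheptene with one acyl group; all five stereocentres are already present and none is made. 32 and 35 map onto 37 atom for atom, with the same configuration at all five centres. The forward step needs an s-cis-capable diazo enone, an alkyne polarised enough to fix the regiochemistry, and neutral conditions.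

32 ⇒ 30 ⇒ 29 ⇒ 28. The C=N2 unit is traced to the methyl group of 30 (diazo transfer), the ring C alkene to two terminal alkenes (metathesis), and the methyl ketone to a carboxylic acid. This is where the precursor design is improved. Acylating a diazoalkane with the enoyl chloride is avoided, because diazoalkanes add across conjugated C=C bonds and the chloride has to be made next to two acid-labile benzylic ethers. The demand is kinetic deprotonation of 30 at the methyl group and not at C8.

28 ⇒ 27 ⇒ 24 + 25. The C2'–O aryl ether bond and then the C3'–C2' bond are cut. Once the 4-methoxybenzyl group is off, the phenol lactone is an isomer of the dihydrofuran acid, so one acid treatment can unmask the phenol, ionise the benzylic lactone C–O bond and close the furan. The C3'–C2' bond comes from a 2-(alkoxycarbonyl)allyl metal and an aldehyde, which puts the acrylate on C3' in the same operation. The demand is catalyst control at C3', since the existing centres are too remote to help.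

24 ⇒ 23 ⇒ 20 + 21, and 20 ⇒ 18. The C3'–Cα bond is cut (α-metallated acrylate plus aldehyde), then the formyl C–C bond (aryl bromide to aryllithium). The demand is an aldehyde addition that tolerates two ortho substituents.

18 ⇒ 14 + 16 (16 ⇒ 15). The C8–C9 bond is cut in the SN2' sense. This sets C8 under CuBr·SMe2 and a chiral diphosphine and installs the vinyl group needed for metathesis. It must come after the carbene step, because a terminal alkene six atoms from a rhodium carbene would be cyclopropanated.

14 ⇒ 12 ⇒ 11 ⇒ 9 ⇒ 5 + 6. The C2–C3 bond is cut as a carbene C–H insertion into the benzylic CH2 of an aryl 4-methoxybenzyl ether, which turns a protecting group into C2 and its aryl ring. The diaryl carbene comes from a hydrazone, and the hydrazone from an aryllithium and a nitrile. The demand is a chiral dirhodium tetracarboxylate, Rh2(PTAD)4, that controls C3; C2 is corrected later by acid.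

5 ⇒ 4 ⇒ 3 ⇒ 1 + 2. Two C–Br bonds, one O–Si bond and two O–benzyl bonds are cut. Both ring A positions that will carry carbon are brominated while the ring is still symmetric and before any other activated arene is present, so no later regiochemical choice between ring A and the dimethoxyphenyl ring arises. The forward demand is clean double etherification and double bromination, each with two equivalents of reagent.

## Other disconnections considered

Alternative 1: The cut is at the C8–C9 and C8–ring D bonds, with C9 as a carbonyl. Forward, the six-membered diaryl ketone A1 would take up 4-methoxyphenyldiazomethane A2 under Sc(OTf)3 and a chiral bis(oxazoline), the ring D carbon migrating to give the seven-membered α-aryl ketone A3.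
- In its favour: ring D arrives intact from a resorcinol building block, C8 is set late by a catalyst, and no photochemistry or diazo ketone is needed. On convergence it is the better plan.
- Against it: A1 is a 10-substituted anthrone, whose C3'–H can tautomerise to the aromatic anthranol and erase C3'. Its carbonyl, flanked by two electron-rich arenes, is a weak acceptor. Two aryl groups of similar migratory aptitude compete. C8–H in A3 is α to a ketone and doubly benzylic. The C9 carbonyl, absent from the target, must then be removed.
- Comparison: the chosen key step delivers the oxidation pattern of the target directly and its regiochemistry follows from alkyne polarity, whereas A3 needs a redox detour. The two plans are equal in ending with a BBr3 deprotection.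

Alternative 2: The cut is at two ring A bonds. Forward, the 4-substituted 1,1-dimethoxy-3-silyloxy diene A4 would add to the 2-bromo enone A5 of a ring D-fused cycloheptenone, and loss of HBr, methanol and the silyl group would give the ring A phenol A6.
- In its favour: the substitution pattern of ring A is fixed by the cycloaddition and not by successive halogenations. On that point it is the better plan, and it is equal to the chosen plan in building an arene by an aromatisation-driven step.
- Against it: the dienophile is a trisubstituted alkene in a seven-membered enone, and the diene carries a branched, stereogenic substituent at its reacting terminus. After the key step the C3' ketone must still be turned into the second dihydrofuran with only substrate control. One methyl ether out of seven must be cleaved selectively for that, although its position ortho to the ketone would help.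
- Comparison: A6 is further from the target than 35 and leaves two stereocentres unset, so more steps follow its key step.

Alternative 3: The cut is at the ring D–C3' bond and the C2'–H bond. Forward, the aryl bromide A7, tethered through C8–C9 to C4 of a 2-arylbenzofuran, would undergo a reductive Heck reaction with Pd(OAc)2, a bisphosphine and HCO2Na to give the heptamethyl ether A8.
- In its favour: ring C and both C2' and C3' are formed in one step, the trans relation follows from syn carbopalladation and hydride delivery, and A8 is one deprotection from the target. On step economy and convergence it is the better plan.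
- Against it: a seven-membered closure onto C3 of a 2-aryl benzofuran is outside the usual five- and six-membered cases. The face of attack must be dictated by C8 through the forming ring or by the ligand, and hydrodebromination competes. A7 still needs an enantioenriched first dihydrofuran and a 1,1,2-triarylethane centre at C8.
- Comparison: its key step must set two stereocentres, where the chosen key step sets none and so carries less stereochemical risk. The two plans are equal in needing a final BBr3 treatment.

Key step: step 18

Remark: (triisopropylsilyloxy)acetylene 33, the chiral ligands and Rh2(PTAD)4 are assumed to be on hand as stock reagents.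
Remark: the ligand antipode named in step 9 is the one expected by analogy to give the configuration drawn; if the sense of induction proves opposite, the mirror-image catalyst is used.

## Route

Step 1
Reactants: 1 3,5-dihydroxybenzyl alcohol; 2 4-methoxybenzyl chloride
Product: 3 [3,5-bis(4-methoxybenzyloxy)phenyl]methanol
Conditions: 2 (2.2 equiv), K2CO3 (3 equiv), n-Bu4NI (cat.), acetone, 56 °C
Reagents that add atoms: 4-methoxybenzyl chloride (the second equivalent of 2), COc1ccc(CCl)cc1
Why: Double Williamson etherification in which each phenol takes one 4-methoxybenzyl group, so two equivalents of 2 end up in 3; K2CO3 ionises only the phenols, so the benzylic alcohol stays free.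

Step 2
Reactants: 3 [3,5-bis(4-methoxybenzyloxy)phenyl]methanol
Product: 4 [2,6-dibromo-3,5-bis(4-methoxybenzyloxy)phenyl]methanol
Conditions: NBS (2.05 equiv), MeCN, 0 → 23 °C
Reagents that add atoms: N-bromosuccinimide (first equivalent), O=C1CCC(=O)N1Br; N-bromosuccinimide (second equivalent), O=C1CCC(=O)N1Br
Why: Electrophilic aromatic bromination, twice; each bromine should enter para to one ether oxygen, while the position between the two bulky benzyloxy groups is shielded and the anisole rings of the protecting groups are much less activated than the resorcinol diether ring.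

Step 3
Reactants: 4 [2,6-dibromo-3,5-bis(4-methoxybenzyloxy)phenyl]methanol
Product: 5 [2,6-dibromo-3,5-bis(4-methoxybenzyloxy)benzyloxy]triisopropylsilane
Conditions: i-Pr3SiCl, imidazole, DMF, 23 °C
Reagents that add atoms: triisopropylsilyl chloride, CC(C)[Si](Cl)(C(C)C)C(C)C
Why: Silylation of the primary alcohol; the bulky triisopropylsilyl group is chosen to suppress oxygen-to-carbon silyl migration in the ortho-lithiated species of step 4 and O–H insertion in step 5.

Step 4
Reactants: 5 [2,6-dibromo-3,5-bis(4-methoxybenzyloxy)benzyloxy]triisopropylsilane; 6 3,5-dimethoxybenzonitrile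
Product: 9 hydrazone of [3-bromo-4,6-bis(4-methoxybenzyloxy)-2-(triisopropylsilyloxymethyl)phenyl](3,5-dimethoxyphenyl)methanone, via aryllithium 7 (not isolated), via NH-ketimine 8 (not isolated)
Conditions: n-BuLi (1.0 equiv), THF, −78 °C; 6, −78 → −20 °C; MeOH; N2H4·H2O, AcOH (cat.), EtOH, 70 °C
Reagents that add atoms: hydrazine, NN
Why: A single lithium–bromine exchange (a second would place two charges on one ring) and addition to the nitrile give the N–H ketimine. Transimination with hydrazine then gives the hydrazone without condensing hydrazine on a di-ortho-substituted benzophenone.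

Step 5
Reactants: 9 hydrazone of step 4
Product: 11 (2S,3R)-5-bromo-3-(3,5-dimethoxyphenyl)-2-(4-methoxyphenyl)-6-(4-methoxybenzyloxy)-4-(triisopropylsilyloxymethyl)-2,3-dihydrobenzofuran (2,3-cis), via diaryldiazomethane 10 (not isolated)
Conditions: MnO2, MeCN, 0 °C; Rh2(PTAD)4 (1 mol %; the enantiomer that gives the (2S,3R) product), 0 °C
Reagents that add atoms: none
Why: Oxidation gives the diaryldiazomethane, whose donor/donor rhodium carbene inserts into the activated benzylic C–H of the ortho 4-methoxybenzyl ether (1,5-insertion, five-membered ring). The chiral dirhodium carboxylate sets C3 and the cis isomer is expected; C2 is provisional and is equilibrated in step 14.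

Step 6
Reactants: 11 silyl ether of step 5
Product: 12 [(2S,3R)-5-bromo-3-(3,5-dimethoxyphenyl)-2-(4-methoxyphenyl)-6-(4-methoxybenzyloxy)-2,3-dihydrobenzofuran-4-yl]methanol
Conditions: n-Bu4NF, THF, 0 → 23 °C
Reagents that add atoms: none
Why: Fluoride-induced desilylation; the aryl bromide, ethers and the dihydrofuran are inert.

Step 7
Reactants: 12 alcohol of step 6
Product: 14 (2S,3R)-5-bromo-4-(chloromethyl)-3-(3,5-dimethoxyphenyl)-2-(4-methoxyphenyl)-6-(4-methoxybenzyloxy)-2,3-dihydrobenzofuran, via mesylate 13 (not isolated)
Conditions: MsCl, Et3N, LiCl, THF/DMF, 0 → 23 °C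
Reagents that add atoms: lithium chloride, [Li+].[Cl-]
Why: Mesylation and in situ SN2 displacement by chloride; the benzylic carbon is meta to both ring oxygens, so the chloride is not prone to ionisation and should keep.

Step 8
Reactants: 15 (E)-3-(4-methoxyphenyl)prop-2-en-1-ol
Product: 16 (E)-1-(3-bromoprop-1-enyl)-4-methoxybenzene
Conditions: PBr3 (0.4 equiv), Et2O, −20 → 0 °C; used at once
Reagents that add atoms: phosphorus tribromide, BrP(Br)Br
Why: Conversion of a primary allylic alcohol into the bromide; the product ionises easily and is therefore taken crude and cold into step 9.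

Step 9
Reactants: 14 benzylic chloride of step 7; 16 (E)-1-(3-bromoprop-1-enyl)-4-methoxybenzene
Product: 18 (2S,3R)-5-bromo-3-(3,5-dimethoxyphenyl)-2-(4-methoxyphenyl)-6-(4-methoxybenzyloxy)-4-[(2R)-2-(4-methoxyphenyl)but-3-enyl]-2,3-dihydrobenzofuran, via benzylmagnesium chloride 17 (not isolated)
Conditions: Mg, Et2O, 0 °C; slow addition to 16, CuBr·SMe2 (5 mol %), (S,S)-Taniaphos (6 mol %), CH2Cl2, −78 °C
Reagents that add atoms: none
Why: Copper-catalysed asymmetric allylic alkylation in the SN2' sense; the chiral diphosphine–copper complex sets C8 at the aryl-bearing carbon of the cinnamyl unit, and the existing centres are too remote to interfere. Magnesium should insert into the benzylic chloride faster than into the hindered aryl bromide.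

Step 10
Reactants: 18 aryl bromide of step 9
Product: 20 (2S,3R)-3-(3,5-dimethoxyphenyl)-2-(4-methoxyphenyl)-6-(4-methoxybenzyloxy)-4-[(2R)-2-(4-methoxyphenyl)but-3-enyl]-2,3-dihydrobenzofuran-5-carbaldehyde, via aryllithium 19 (not isolated)
Conditions: n-BuLi, THF, −78 °C; DMF; aq. NH4Cl
Reagents that add atoms: N,N-dimethylformamide, CN(C)C=O
Why: Lithium–bromine exchange and formylation; at −78 °C the exchange should outrun deprotonation of the doubly benzylic C–H bonds, and the terminal alkene is inert.

Step 11
Reactants: 20 aldehyde of step 10; 21 methyl propiolate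
Product: 23 methyl 2-[hydroxy(Ar5)methyl]acrylate (Ar5 = the 2,3-dihydrobenzofuran-5-yl group of 20; both carbinol epimers), via vinylalane 22 (not isolated)
Conditions: i-Bu2AlH, N-methylmorpholine N-oxide, THF, 0 °C; 21; then 20, 0 → 23 °C
Reagents that add atoms: none
Why: Hydroalumination of the propiolate gives an α-aluminated acrylate that adds to the aldehyde (vinylalumination route to a Morita–Baylis–Hillman adduct), which does not depend on the slow amine-catalysed reaction of a di-ortho-substituted, electron-rich aldehyde. The new carbinol centre is not controlled and is removed in step 12.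

Step 12
Reactants: 23 allylic alcohol of step 11
Product: 24 methyl (Z)-2-(bromomethyl)-3-(Ar5)acrylate
Conditions: NBS, Me2S, CH2Cl2, 0 °C; then 23, 0 → 23 °C
Reagents that add atoms: N-bromosuccinimide, O=C1CCC(=O)N1Br
Why: The bromosulfonium reagent of the Corey–Kim type activates the alcohol and bromide enters at the CH2 terminus with allylic transposition (SN2'), giving the conjugated bromide; premixing with Me2S should keep NBS from brominating the activated arenes.

Step 13
Reactants: 24 allylic bromide of step 12; 25 4-methoxybenzaldehyde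
Product: 27 4,5-cis-5-(4-methoxyphenyl)-3-methylidene-4-(Ar5)dihydrofuran-2(3H)-one, via hydroxy ester 26 (not isolated)
Conditions: CrCl2 (10 mol %), tridentate carbazole bis(oxazoline) ligand (12 mol %), i-Pr2NEt, Mn powder, Me3SiCl, THF, 23 °C; aq. citric acid work-up; PPTS (cat.), CH2Cl2, 23 °C
Reagents that add atoms: none
Why: Catalytic asymmetric Nozaki–Hiyama–Kishi-type 2-(alkoxycarbonyl)allylation: the allylchromium species adds through its aryl-bearing γ-carbon in a six-membered transition state. The chiral ligand fixes the aldehyde face and the closed transition state relays this to C3' (the ring carbon bonded to Ar5). Mild acid closes the lactone; the configuration at the lactone C5 is erased in step 14, so only C3' has to be right.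

Step 14
Reactants: 27 lactone of step 13
Product: 28 2-[(2,3-trans,5,6-trans)-3-(3,5-dimethoxyphenyl)-2,6-bis(4-methoxyphenyl)-4-[(2R)-2-(4-methoxyphenyl)but-3-enyl]-2,3,5,6-tetrahydrobenzo[1,2-b:5,4-b']difuran-5-yl]acrylic acid
Conditions: CF3CO2H/CH2Cl2 (1:4), pentamethylbenzene (5 equiv), 0 → 23 °C
Reagents that add atoms: none
Why: Acid removes the aryl 4-methoxybenzyl ether (cation trapped by pentamethylbenzene) and ionises the benzylic lactone C–O bond to a 4-methoxybenzylic cation, which the freed ortho phenol captures in a 5-exo closure (SN1 etherification), releasing the carboxylic acid. C2' and, by the same reversible ionisation, C2 of the first ring should settle in the more stable trans arrangement, while C3 and C3' are not touched.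

Step 15
Reactants: 28 acrylic acid of step 14
Product: 29 3-[the tetrahydrobenzodifuran-5-yl group of 28]but-3-en-2-one
Conditions: MeLi (3 equiv), THF, 0 °C; inverse quench into aq. NH4Cl
Reagents that add atoms: methyllithium, [Li]C
Why: Addition of methyllithium to the lithium carboxylate gives a dilithio gem-diolate that collapses to the methyl ketone only on hydrolysis, so over-addition is held back. At this stage C8 is not yet vinylogously linked to the carbonyl group, so it is not at risk.

Step 16
Reactants: 29 dienone of step 15
Product: 30 cycloheptene-fused methyl ketone (ring C closed between the former vinyl CH and the enone α-carbon of 29; acetyl on the alkene carbon bonded to C3', C8 next to the alkene CH; pentamethyl ether, configuration as in 37)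
Conditions: second-generation Grubbs catalyst (10 mol %), 1,4-benzoquinone (20 mol %), PhMe (2 mM), 80 °C
Reagents that add atoms: none
Why: Ring-closing metathesis of a terminal alkene with a 1,1-disubstituted enone gives the trisubstituted cycloheptene with loss of ethene; the two alkenes sit on ortho positions of ring A, and benzoquinone should suppress ruthenium hydride migration of the alkene towards C8.

Step 17
Reactants: 30 methyl ketone of step 16
Product: 32 cycloheptenyl diazomethyl ketone (30 with COCHN2 in place of COCH3), via trifluoroacetyl ketone 31 (not isolated)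
Conditions: LiN(SiMe3)2, THF, −78 °C; CF3CO2CH2CF3; then 4-acetamidobenzenesulfonyl azide, Et3N, H2O (1 equiv), MeCN, 23 °C
Reagents that add atoms: 4-acetamidobenzenesulfonyl azide, CC(=O)Nc1ccc(cc1)S(=O)(=O)N=[N+]=[N-]
Why: Detrifluoroacetylative diazo transfer: the kinetic cross-conjugated enolate at the methyl group is trifluoroacetylated, and diazo transfer to the activated methylene then expels the trifluoroacetyl group on the sulfonamide nitrogen. This avoids both diazomethane, which adds to conjugated alkenes, and an acid chloride.

Step 18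
Reactants: 32 cycloheptenyl diazomethyl ketone; 33 (triisopropylsilyloxy)acetylene
Product: 35 pentamethyl ether of 37 with ring D as free phenol (next to the fusion carbon bonded to C8) and triisopropylsilyl ether (meta to it), via vinylcyclobutenone 34 (not isolated)
Conditions: 33 (2 equiv), ClCH2CH2Cl (0.05 M), Ar, hν (365 nm), 23 °C; then 80 °C
Reagents that add atoms: none
Why: Light expels N2 from 32 and the cycloheptenyl group migrates to the former diazo carbon (Wolff rearrangement), giving a vinylketene whose alkene is the ring C double bond. The polarised siloxyalkyne 33 adds to the ketene C=C in a [2+2] cycloaddition, its nucleophilic CH terminus bonding to the ketene carbonyl carbon, so cyclobutenone 34 carries the silyloxy group at C3 and the cycloheptenyl group at C4. Heating opens 34 by 4π-electrocyclic cleavage of the C1–C4 bond to a dienylketene, which closes by 6π-electrocyclisation between the ketene carbon and the cycloheptene CH; tautomerisation of the cyclohexadienone gives the phenol. Ring D is thus closed in the six-membered 6π-electrocyclic mode with aromatisation as driving force; this is the photochemical Wolff variant of the Danheiser benzannulation, known for α-diazo enones and siloxyalkynes. No stereocentre is created, because the sp3 carbon of 34 is transient and the former alkene carbons become aromatic. The selectivity needed is regiochemical and is fixed by the alkyne polarity, which places the free OH next to the fusion carbon bonded to C8 and the silyl ether meta to it. Irradiation at 365 nm, where the anisole rings do not absorb, and neutral conditions should leave C8 (γ to the carbonyl), the two acid-labile benzylic ethers and all five stereocentres untouched.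

Step 19
Reactants: 35 silyl ether of step 18
Product: 36 pentamethyl ether of 37 with ring D as free resorcinol
Conditions: n-Bu4NF, THF, 0 °C; aq. NH4Cl
Reagents that add atoms: none
Why: Fluoride cleaves the aryl silyl ether; done before the Lewis acid step so that the last step has only methyl ethers to remove.

Step 20
Reactants: 36 pentamethyl ether of step 19
Product: 37 target CNP0136963.1 (hexaphenol)
Conditions: BBr3 (20 equiv), CH2Cl2, −78 → 23 °C; MeOH
Reagents that add atoms: none
Why: Lewis-acid demethylation of five aryl methyl ethers; the two trans dihydrofurans are the thermodynamic isomers, so reversible ionisation at C2 or C2' should return the same configuration.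

## Compound list

1 | 3,5-dihydroxybenzyl alcohol | OCc1cc(O)cc(O)c1 | starting material
2 | 4-methoxybenzyl chloride | COc1ccc(CCl)cc1 | starting material
3 | [3,5-bis(4-methoxybenzyloxy)phenyl]methanol | OCc1cc(OCc2ccc(OC)cc2)cc(OCc2ccc(OC)cc2)c1 | intermediate
4 | [2,6-dibromo-3,5-bis(4-methoxybenzyloxy)phenyl]methanol | OCc1c(Br)c(OCc2ccc(OC)cc2)cc(OCc2ccc(OC)cc2)c1Br | intermediate
5 | [2,6-dibromo-3,5-bis(4-methoxybenzyloxy)benzyloxy]triisopropylsilane | CC(C)[Si](OCc1c(Br)c(OCc2ccc(OC)cc2)cc(OCc2ccc(OC)cc2)c1Br)(C(C)C)C(C)C | intermediate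
6 | 3,5-dimethoxybenzonitrile | COc1cc(C#N)cc(OC)c1 | starting material
7 | monolithio derivative of 5 (Li in place of one Br) | [Li]c1c(CO[Si](C(C)C)(C(C)C)C(C)C)c(Br)c(OCc2ccc(OC)cc2)cc1OCc1ccc(OC)cc1 | intermediate
8 | [3-bromo-4,6-bis(4-methoxybenzyloxy)-2-(triisopropylsilyloxymethyl)phenyl](3,5-dimethoxyphenyl)methanimine | N=C(c1cc(OC)cc(OC)c1)c1c(CO[Si](C(C)C)(C(C)C)C(C)C)c(Br)c(OCc2ccc(OC)cc2)cc1OCc1ccc(OC)cc1 | intermediate
9 | hydrazone of [3-bromo-4,6-bis(4-methoxybenzyloxy)-2-(triisopropylsilyloxymethyl)phenyl](3,5-dimethoxyphenyl)methanone | NN=C(c1cc(OC)cc(OC)c1)c1c(CO[Si](C(C)C)(C(C)C)C(C)C)c(Br)c(OCc2ccc(OC)cc2)cc1OCc1ccc(OC)cc1 | intermediate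
10 | [3-bromo-4,6-bis(4-methoxybenzyloxy)-2-(triisopropylsilyloxymethyl)phenyl](3,5-dimethoxyphenyl)diazomethane | [N-]=[N+]=C(c1cc(OC)cc(OC)c1)c1c(CO[Si](C(C)C)(C(C)C)C(C)C)c(Br)c(OCc2ccc(OC)cc2)cc1OCc1ccc(OC)cc1 | intermediate
11 | (2S,3R)-5-bromo-3-(3,5-dimethoxyphenyl)-2-(4-methoxyphenyl)-6-(4-methoxybenzyloxy)-4-(triisopropylsilyloxymethyl)-2,3-dihydrobenzofuran (2,3-cis) | CC(C)[Si](OCc1c(Br)c(OCc2ccc(OC)cc2)cc2c1[C@@H](c1cc(OC)cc(OC)c1)[C@@H](c1ccc(OC)cc1)O2)(C(C)C)C(C)C | intermediate
12 | [(2S,3R)-5-bromo-3-(3,5-dimethoxyphenyl)-2-(4-methoxyphenyl)-6-(4-methoxybenzyloxy)-2,3-dihydrobenzofuran-4-yl]methanol | OCc1c(Br)c(OCc2ccc(OC)cc2)cc2c1[C@@H](c1cc(OC)cc(OC)c1)[C@@H](c1ccc(OC)cc1)O2 | intermediate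
13 | methanesulfonate of 12 | CS(=O)(=O)OCc1c(Br)c(OCc2ccc(OC)cc2)cc2c1[C@@H](c1cc(OC)cc(OC)c1)[C@@H](c1ccc(OC)cc1)O2 | intermediate
14 | (2S,3R)-5-bromo-4-(chloromethyl)-3-(3,5-dimethoxyphenyl)-2-(4-methoxyphenyl)-6-(4-methoxybenzyloxy)-2,3-dihydrobenzofuran | ClCc1c(Br)c(OCc2ccc(OC)cc2)cc2c1[C@@H](c1cc(OC)cc(OC)c1)[C@@H](c1ccc(OC)cc1)O2 | intermediate
15 | (E)-3-(4-methoxyphenyl)prop-2-en-1-ol | COc1ccc(/C=C/CO)cc1 | starting material
16 | (E)-1-(3-bromoprop-1-enyl)-4-methoxybenzene | COc1ccc(/C=C/CBr)cc1 | intermediate
17 | benzylmagnesium chloride derived from 14 | Cl[Mg]Cc1c(Br)c(OCc2ccc(OC)cc2)cc2c1[C@@H](c1cc(OC)cc(OC)c1)[C@@H](c1ccc(OC)cc1)O2 | intermediate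
18 | (2S,3R)-5-bromo-3-(3,5-dimethoxyphenyl)-2-(4-methoxyphenyl)-6-(4-methoxybenzyloxy)-4-[(2R)-2-(4-methoxyphenyl)but-3-enyl]-2,3-dihydrobenzofuran | COc1ccc([C@@H](C=C)Cc2c(Br)c(OCc3ccc(OC)cc3)cc3c2[C@@H](c2cc(OC)cc(OC)c2)[C@@H](c2ccc(OC)cc2)O3)cc1 | intermediate
19 | 5-lithio derivative of 18 (Li in place of Br) | COc1ccc([C@@H](C=C)Cc2c([Li])c(OCc3ccc(OC)cc3)cc3c2[C@@H](c2cc(OC)cc(OC)c2)[C@@H](c2ccc(OC)cc2)O3)cc1 | intermediate
20 | (2S,3R)-3-(3,5-dimethoxyphenyl)-2-(4-methoxyphenyl)-6-(4-methoxybenzyloxy)-4-[(2R)-2-(4-methoxyphenyl)but-3-enyl]-2,3-dihydrobenzofuran-5-carbaldehyde | COc1ccc([C@@H](C=C)Cc2c(C=O)c(OCc3ccc(OC)cc3)cc3c2[C@@H](c2cc(OC)cc(OC)c2)[C@@H](c2ccc(OC)cc2)O3)cc1 | intermediate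
21 | methyl propiolate | C#CC(=O)OC | starting material
22 | methyl 2-(diisobutylalumanyl)acrylate | C=C(C(=O)OC)[Al](CC(C)C)CC(C)C | intermediate
23 | methyl 2-[hydroxy(Ar5)methyl]acrylate, both carbinol epimers (Ar5 = dihydrobenzofuran-5-yl group of 20) | COc1ccc([C@@H](C=C)Cc2c(C(O)C(=C)C(=O)OC)c(OCc3ccc(OC)cc3)cc3c2[C@@H](c2cc(OC)cc(OC)c2)[C@@H](c2ccc(OC)cc2)O3)cc1 | intermediate
24 | methyl (Z)-2-(bromomethyl)-3-(Ar5)acrylate | COc1ccc([C@@H](C=C)Cc2c(/C=C(\CBr)C(=O)OC)c(OCc3ccc(OC)cc3)cc3c2[C@@H](c2cc(OC)cc(OC)c2)[C@@H](c2ccc(OC)cc2)O3)cc1 | intermediate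
25 | 4-methoxybenzaldehyde | COc1ccc(C=O)cc1 | starting material
26 | methyl 4-hydroxy-4-(4-methoxyphenyl)-2-methylidene-3-(Ar5)butanoate (relative configuration as in lactone 27) | COc1ccc([C@@H](C=C)Cc2c([C@@H]([C@H](O)c3ccc(OC)cc3)C(=C)C(=O)OC)c(OCc3ccc(OC)cc3)cc3c2[C@@H](c2cc(OC)cc(OC)c2)[C@@H](c2ccc(OC)cc2)O3)cc1 | intermediate
27 | 4,5-cis-5-(4-methoxyphenyl)-3-methylidene-4-(Ar5)dihydrofuran-2(3H)-one | COc1ccc([C@@H](C=C)Cc2c([C@H]3[C@@H](c4ccc(OC)cc4)OC(=O)C3=C)c(OCc3ccc(OC)cc3)cc3c2[C@@H](c2cc(OC)cc(OC)c2)[C@@H](c2ccc(OC)cc2)O3)cc1 | intermediate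
28 | 2-[(2,3-trans,5,6-trans)-3-(3,5-dimethoxyphenyl)-2,6-bis(4-methoxyphenyl)-4-[(2R)-2-(4-methoxyphenyl)but-3-enyl]-2,3,5,6-tetrahydrobenzo[1,2-b:5,4-b']difuran-5-yl]acrylic acid | COc1ccc([C@@H](C=C)Cc2c3c(cc4c2[C@@H](c2cc(OC)cc(OC)c2)[C@H](c2ccc(OC)cc2)O4)O[C@H](c2ccc(OC)cc2)[C@H]3C(=C)C(=O)O)cc1 | intermediate
29 | 3-[tetrahydrobenzodifuran-5-yl group of 28]but-3-en-2-one | COc1ccc([C@@H](C=C)Cc2c3c(cc4c2[C@@H](c2cc(OC)cc(OC)c2)[C@H](c2ccc(OC)cc2)O4)O[C@H](c2ccc(OC)cc2)[C@H]3C(=C)C(C)=O)cc1 | intermediate
30 | cycloheptene-fused methyl ketone (ring C closed; acetyl on the alkene carbon bonded to C3') | COc1ccc([C@@H]2Cc3c4c(cc5c3[C@@H](c3cc(OC)cc(OC)c3)[C@H](c3ccc(OC)cc3)O5)O[C@H](c3ccc(OC)cc3)[C@H]4C(C(C)=O)=C2)cc1 | intermediate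
31 | 4,4,4-trifluoro-1-(cycloheptenyl)butane-1,3-dione derived from 30 | COc1ccc([C@@H]2Cc3c4c(cc5c3[C@@H](c3cc(OC)cc(OC)c3)[C@H](c3ccc(OC)cc3)O5)O[C@H](c3ccc(OC)cc3)[C@H]4C(C(=O)CC(=O)C(F)(F)F)=C2)cc1 | intermediate
32 | cycloheptenyl diazomethyl ketone (pentamethyl ether, both dihydrofurans in place) | COc1ccc([C@@H]2Cc3c4c(cc5c3[C@@H](c3cc(OC)cc(OC)c3)[C@H](c3ccc(OC)cc3)O5)O[C@H](c3ccc(OC)cc3)[C@H]4C(C(=O)C=[N+]=[N-])=C2)cc1 | intermediate
33 | (triisopropylsilyloxy)acetylene | C#CO[Si](C(C)C)(C(C)C)C(C)C | starting material
34 | 4-(cycloheptenyl)-3-(triisopropylsilyloxy)cyclobut-2-en-1-one (ring carbon C4 epimers) | COc1ccc([C@@H]2Cc3c4c(cc5c3[C@@H](c3cc(OC)cc(OC)c3)[C@H](c3ccc(OC)cc3)O5)O[C@H](c3ccc(OC)cc3)[C@H]4C(C3C(=O)C=C3O[Si](C(C)C)(C(C)C)C(C)C)=C2)cc1 | intermediate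
35 | pentamethyl ether of 37 with ring D as phenol and triisopropylsilyl ether | COc1ccc([C@@H]2Cc3c4c(cc5c3[C@@H](c3cc(OC)cc(OC)c3)[C@H](c3ccc(OC)cc3)O5)O[C@H](c3ccc(OC)cc3)[C@H]4c3cc(O[Si](C(C)C)(C(C)C)C(C)C)cc(O)c32)cc1 | intermediate
36 | pentamethyl ether of 37 with ring D as free resorcinol | COc1ccc([C@@H]2Cc3c4c(cc5c3[C@@H](c3cc(OC)cc(OC)c3)[C@H](c3ccc(OC)cc3)O5)O[C@H](c3ccc(OC)cc3)[C@H]4c3cc(O)cc(O)c32)cc1 | intermediate
37 | CNP0136963.1 | Oc1ccc([C@@H]2Cc3c4c(cc5c3[C@@H](c3cc(O)cc(O)c3)[C@H](c3ccc(O)cc3)O5)O[C@H](c3ccc(O)cc3)[C@H]4c3cc(O)cc(O)c32)cc1 | target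

## Step count and least certain steps

Total: 20 steps. Longest linear sequence: 19 steps (steps 1–7 and 9–20); step 8 is a one-step side branch.

**Step 18 (key step).** The most likely failure is slow capture of a hindered vinylketene: its ketene CH hangs on a fully substituted alkene carbon next to C3', so the ketene may be lost to traces of water or to the product phenol before the alkyne adds. A substrate with five anisole-type rings may also undergo other photoreactions. The fallback separates the rearrangement from the annulation and runs both in the dark. Setting out from 32, a Wolff rearrangement with PhCO2Ag and Et3N in THF/H2O should give the homologous cycloheptenylacetic acid F1. The Ghosez reagent (1-chloro-N,N,2-trimethylprop-1-enylamine) should convert it under neutral conditions into the acid chloride F2. Slow addition of Et3N to F2 and 33 in toluene at 80 °C would generate the same vinylketene by dehydrochlorination, and the cycloaddition, ring opening and electrocyclisation sequence comes back to the route at 35.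

**Step 5.** The most likely failure is loss of enantiocontrol, with some diversion to azine, because the carbene carbon carries an aryl group with two ortho substituents and is more crowded than the usual substrates. The fallback replaces asymmetric catalysis by resolution. Setting out from 9, oxidation with MnO2 and insertion with the achiral Rh2(OAc)4 should give the racemic cis-dihydrobenzofuran F3, and n-Bu4NF the racemic alcohol F4. Esterification with (S)-methoxy(phenyl)acetic acid (DCC, DMAP) would give two diastereomeric esters, from which the wanted (S)-methoxy(phenyl)acetate F5 is separated by chromatography. K2CO3 in MeOH cleaves F5 and the route is rejoined at 12.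

**Step 9.** The most likely failure is in forming and using the benzylic Grignard reagent: Wurtz coupling, or internal proton transfer from the neighbouring doubly benzylic C3–H with opening of the dihydrofuran, and a hindered nucleophile that lowers SN2' selectivity and enantioselectivity. The fallback uses 14 as the electrophile in an Evans alkylation. The acyl oxazolidinone (S)-4-benzyl-3-[(4-methoxyphenyl)acetyl]oxazolidin-2-one F6 is made from the commercial auxiliary and 4-methoxyphenylacetyl chloride (n-BuLi, THF, −78 °C). Its sodium enolate (NaN(SiMe3)2, THF, −78 °C) is alkylated by 14 (NaI added) to give the imide F7 with C8 set by the auxiliary. LiBH4 should give the primary alcohol F8 and Dess–Martin periodinane the α-aryl aldehyde F9; methylenation with Ph3P=CH2 at −78 °C returns to the route at 18.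

**Step 13.** The most likely failure is slow addition of a crowded allylchromium species through its aryl-bearing carbon, with erosion of diastereo- and enantiocontrol at C3'. The fallback uses a boron reagent and a metal-free closed transition state. Setting out from 24, B2pin2 and Pd2(dba)3 (cat.) should give the allylboronate F10 (CH2Bpin in place of CH2Br, same alkene geometry). Allylboration of 25 under a chiral BINOL-derived phosphoric acid would give 26, which is lactonised as before, so the route is rejoined at 27.

**Step 14.** The most likely failures are loss of the C3'–H proton from the C2' cation (an E1 path that would erase C3'), alkylation of the electron-rich rings by the 4-methoxybenzyl cation, and incomplete cis-to-trans equilibration at C2. The fallback separates dealkylation from isomerisation. Setting out from 27, BCl3 and pentamethylbenzene in CH2Cl2 at −78 °C should remove only the aryl 4-methoxybenzyl ether, giving the phenol lactone F11. With no benzyl cation left in the flask, a catalytic Lewis acid (Sc(OTf)3 in (CF3)2CHOH, 0 °C) would convert F11 into the dihydrofuran acid and equilibrate C2, returning to the route at 28.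

**Step 17.** The most likely failure is competing deprotonation at C8, which is γ to the carbonyl and also benzylic, during enolate formation; this would epimerise C8 or move the alkene. The fallback avoids enolate chemistry. Setting out from 28, ring-closing metathesis under the conditions of step 16 should give the cycloheptene carboxylic acid F12, and the Ghosez reagent the acid chloride F13. Me3SiCHN2 in MeCN/THF at 0 °C would then give the diazo ketone, so the route is rejoined at 32 and 29 and 30 are bypassed.

## Further compounds

F1 | step 18 | cycloheptenylacetic acid (32 with CH2CO2H in place of COCHN2) | COc1ccc([C@@H]2Cc3c4c(cc5c3[C@@H](c3cc(OC)cc(OC)c3)[C@H](c3ccc(OC)cc3)O5)O[C@H](c3ccc(OC)cc3)[C@H]4C(CC(=O)O)=C2)cc1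
F2 | step 18 | cycloheptenylacetyl chloride derived from F1 | COc1ccc([C@@H]2Cc3c4c(cc5c3[C@@H](c3cc(OC)cc(OC)c3)[C@H](c3ccc(OC)cc3)O5)O[C@H](c3ccc(OC)cc3)[C@H]4C(CC(=O)Cl)=C2)cc1
F3 | step 5 | racemic cis-dihydrobenzofuran (racemate of 11; one enantiomer drawn) | CC(C)[Si](OCc1c(Br)c(OCc2ccc(OC)cc2)cc2c1[C@@H](c1cc(OC)cc(OC)c1)[C@@H](c1ccc(OC)cc1)O2)(C(C)C)C(C)C
F4 | step 5 | racemic alcohol (racemate of 12; one enantiomer drawn) | OCc1c(Br)c(OCc2ccc(OC)cc2)cc2c1[C@@H](c1cc(OC)cc(OC)c1)[C@@H](c1ccc(OC)cc1)O2
F5 | step 5 | (S)-methoxy(phenyl)acetate of 12 | CO[C@H](C(=O)OCc1c(Br)c(OCc2ccc(OC)cc2)cc2c1[C@@H](c1cc(OC)cc(OC)c1)[C@@H](c1ccc(OC)cc1)O2)c1ccccc1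
F6 | step 9 | (S)-4-benzyl-3-[(4-methoxyphenyl)acetyl]oxazolidin-2-one | COc1ccc(CC(=O)N2C(=O)OC[C@@H]2Cc2ccccc2)cc1
F7 | step 9 | alkylated imide (18 with the N-acyl oxazolidinone in place of the vinyl group) | COc1ccc([C@@H](C(=O)N2C(=O)OC[C@@H]2Cc2ccccc2)Cc2c(Br)c(OCc3ccc(OC)cc3)cc3c2[C@@H](c2cc(OC)cc(OC)c2)[C@@H](c2ccc(OC)cc2)O3)cc1
F8 | step 9 | primary alcohol (18 with CH2OH in place of the vinyl group) | COc1ccc([C@@H](CO)Cc2c(Br)c(OCc3ccc(OC)cc3)cc3c2[C@@H](c2cc(OC)cc(OC)c2)[C@@H](c2ccc(OC)cc2)O3)cc1
F9 | step 9 | α-aryl aldehyde (18 with CHO in place of the vinyl group) | COc1ccc([C@@H](C=O)Cc2c(Br)c(OCc3ccc(OC)cc3)cc3c2[C@@H](c2cc(OC)cc(OC)c2)[C@@H](c2ccc(OC)cc2)O3)cc1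
F10 | step 13 | allylboronate (24 with CH2B(pin) in place of CH2Br) | COc1ccc([C@@H](C=C)Cc2c(/C=C(\CB3OC(C)(C)C(C)(C)O3)C(=O)OC)c(OCc3ccc(OC)cc3)cc3c2[C@@H](c2cc(OC)cc(OC)c2)[C@@H](c2ccc(OC)cc2)O3)cc1
F11 | step 14 | phenol lactone (27 without the 4-methoxybenzyl group) | COc1ccc([C@@H](C=C)Cc2c([C@H]3[C@@H](c4ccc(OC)cc4)OC(=O)C3=C)c(O)cc3c2[C@@H](c2cc(OC)cc(OC)c2)[C@@H](c2ccc(OC)cc2)O3)cc1
F12 | step 17 | cycloheptene carboxylic acid (30 with CO2H in place of COCH3) | COc1ccc([C@@H]2Cc3c4c(cc5c3[C@@H](c3cc(OC)cc(OC)c3)[C@H](c3ccc(OC)cc3)O5)O[C@H](c3ccc(OC)cc3)[C@H]4C(C(=O)O)=C2)cc1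
F13 | step 17 | cycloheptene carbonyl chloride derived from F12 | COc1ccc([C@@H]2Cc3c4c(cc5c3[C@@H](c3cc(OC)cc(OC)c3)[C@H](c3ccc(OC)cc3)O5)O[C@H](c3ccc(OC)cc3)[C@H]4C(C(=O)Cl)=C2)cc1
A1 | alternative 1 | six-membered diaryl ketone of the 10-substituted anthrone type | O=C1c2c3c(cc4c2[C@@H](c2cc(OC)cc(OC)c2)[C@H](c2ccc(OC)cc2)O4)O[C@H](c2ccc(OC)cc2)[C@H]3c2cc(OC)cc(OC)c21
A2 | alternative 1 | 4-methoxyphenyldiazomethane | COc1ccc(C=[N+]=[N-])cc1
A3 | alternative 1 | seven-membered α-aryl ketone (heptamethyl ether) | COc1ccc([C@@H]2C(=O)c3c4c(cc5c3[C@@H](c3cc(OC)cc(OC)c3)[C@H](c3ccc(OC)cc3)O5)O[C@H](c3ccc(OC)cc3)[C@H]4c3cc(OC)cc(OC)c32)cc1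
A4 | alternative 2 | 4-substituted 1,1-dimethoxy-3-(trimethylsilyloxy)buta-1,3-diene | COC(OC)=CC(O[Si](C)(C)C)=C[C@@H](c1cc(OC)cc(OC)c1)[C@H](c1ccc(OC)cc1)O[Si](C)(C)C(C)(C)C
A5 | alternative 2 | 2-bromo enone of the ring D-fused cycloheptenone | COc1ccc([C@@H]2CC=C(Br)C(=O)c3cc(OC)cc(OC)c32)cc1
A6 | alternative 2 | ring A phenol methyl ether fused to the seven-membered ketone | COc1ccc([C@@H]2Cc3c(c(OC)cc(O)c3[C@@H](c3cc(OC)cc(OC)c3)[C@H](c3ccc(OC)cc3)O[Si](C)(C)C(C)(C)C)C(=O)c3cc(OC)cc(OC)c32)cc1
A7 | alternative 3 | ring D aryl bromide tethered to C4 of the 2-(4-methoxyphenyl)benzofuran | COc1ccc([C@@H](c2c(Br)cc(OC)cc2OC)Cc2c3cc(-c4ccc(OC)cc4)oc3cc3c2[C@@H](c2cc(OC)cc(OC)c2)[C@H](c2ccc(OC)cc2)O3)cc1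
A8 | alternative 3 | heptamethyl ether of 37 | COc1ccc([C@@H]2Cc3c4c(cc5c3[C@@H](c3cc(OC)cc(OC)c3)[C@H](c3ccc(OC)cc3)O5)O[C@H](c3ccc(OC)cc3)[C@H]4c3cc(OC)cc(OC)c32)cc1
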